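Ring C (O1–C2–C3–C4–C4a–C8a) is split into a heterodiene and a dienophile. O1=C8a–C4a=C4 is the ortho-quinone methide of phloroglucinol ring A. C2=C3 is an (E)-styrene of catechol ring B whose C3 carries a pinacol boronate as masked hydroxyl. One chiral-acid-catalysed inverse-demand hetero-Diels–Alder reaction forms C4–C3 and O1–C2, closes ring C and sets both stereocentres, the E geometry becoming the 2,3-trans relation. The precursor is a salicyl alcohol in which only the phenol next to the prenyl group is free, so only the 8-prenyl isomer can arise. Stereoretentive C–B oxidation and desilylation finish the synthesis.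

Key step: step 6

Abbreviations: TBS = tert-butyldimethylsilyl; Bpin = 4,4,5,5-tetramethyl-1,3,2-dioxaborolan-2-yl; prenyl = 3-methylbut-2-en-1-yl. Flavan numbering is used for ring atoms.

Assumption: the sense of induction of the chiral acid in step 6 has no close precedent. Of its two equally available enantiomers, the one shown by a pilot run to favour the (2S,3S)-boronate is chosen.

Step 1
Reactants: 1 2,4,6-trihydroxybenzaldehyde; 2 prenyl bromide (1-bromo-3-methylbut-2-ene)
Product: 3 2,4,6-trihydroxy-3-(3-methylbut-2-en-1-yl)benzaldehyde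
Conditions: KOH (1 equiv), 2 (1 equiv), MeOH/H2O, 0 °C to rt
Reagents that add atoms: none
Why: C-alkylation of an acylphloroglucinol phenoxide: in protic medium the ambident anion of 1 should react with the allylic bromide at ring carbon, and since the two free ring positions of 1 are equivalent only one mono-C-prenyl isomer is possible.

Step 2
Reactants: 3 2,4,6-trihydroxy-3-(3-methylbut-2-en-1-yl)benzaldehyde
Product: 4 4,6-bis(tert-butyldimethylsilyloxy)-2-hydroxy-3-(3-methylbut-2-en-1-yl)benzaldehyde
Conditions: TBSCl (2.1 equiv), imidazole, CH2Cl2/DMF, −10 to 0 °C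
Reagents that add atoms: TBSCl, CC(C)(C)[Si](C)(C)Cl
Why: Site-selective silyl ether formation: the unchelated 4-OH reacts first, and of the two carbonyl-chelated ortho-hydroxyls the bulky TBSCl should take the one flanked by H (6-OH), leaving free the hydroxyl wedged between CHO and prenyl.

Step 3
Reactants: 4 4,6-bis(tert-butyldimethylsilyloxy)-2-hydroxy-3-(3-methylbut-2-en-1-yl)benzaldehyde
Product: 5 3,5-bis(tert-butyldimethylsilyloxy)-2-(hydroxymethyl)-6-(3-methylbut-2-en-1-yl)phenol
Conditions: NaBH4, THF/MeOH, −10 °C, short contact; pH 7 buffer quench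
Reagents that add atoms: none
Why: Borohydride 1,2-reduction of the aldehyde, in which low temperature and a neutral quench should keep the electron-rich salicyl alcohol from ionising, while silyl ethers and the prenyl alkene are inert to NaBH4.

Step 4
Reactants: 6 3,4-dihydroxybenzaldehyde
Product: 7 3,4-bis(tert-butyldimethylsilyloxy)benzaldehyde
Conditions: TBSCl (2.3 equiv), imidazole, DMF, rt
Reagents that add atoms: TBSCl, CC(C)(C)[Si](C)(C)Cl
Why: Standard silyl ether formation on both catechol hydroxyls, chosen because fluoride removes the groups at the end without touching the prenyl alkene.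

Step 5
Reactants: 7 3,4-bis(tert-butyldimethylsilyloxy)benzaldehyde; 8 bis(4,4,5,5-tetramethyl-1,3,2-dioxaborolan-2-yl)methane
Product: 10 (E)-2-[3,4-bis(tert-butyldimethylsilyloxy)styryl]-4,4,5,5-tetramethyl-1,3,2-dioxaborolane, via lithiated diborylmethane 9 (not isolated)
Conditions: 8, LiTMP (lithium 2,2,6,6-tetramethylpiperidide), THF, 0 °C; then 7, −78 °C to rt
Reagents that add atoms: none
Why: Boron–Wittig olefination: the α-boryl carbanion 9 adds to the aldehyde and syn B–O elimination should give the (E)-alkenyl boronate, the geometry that later becomes the 2,3-trans relation.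

Step 6
Reactants: 5 3,5-bis(tert-butyldimethylsilyloxy)-2-(hydroxymethyl)-6-(3-methylbut-2-en-1-yl)phenol; 10 (E)-2-[3,4-bis(tert-butyldimethylsilyloxy)styryl]-4,4,5,5-tetramethyl-1,3,2-dioxaborolane
Product: 12 (2S,3S)-5,7-bis(tert-butyldimethylsilyloxy)-2-[3,4-bis(tert-butyldimethylsilyloxy)phenyl]-8-(3-methylbut-2-en-1-yl)-3-(4,4,5,5-tetramethyl-1,3,2-dioxaborolan-2-yl)chroman (2,3-trans), via ortho-quinone methide 11 (not isolated)
Conditions: 10 (2 equiv), 3,3'-bis(2,4,6-triisopropylphenyl)-1,1'-binaphthyl-2,2'-diyl N-triflylphosphoramide (10 mol %, the enantiomer that gives the drawn configuration), 5 Å MS, toluene, −40 °C, slow addition of 5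
Reagents that add atoms: none
Why: Proposed new method: the chiral acid dehydrates 5 to ortho-quinone methide 11, which stays hydrogen-bonded and ion-paired through O1 to the chiral phosphoramide anion, and the alkene of 10 adds in a concerted but highly asynchronous inverse-electron-demand [4+2] cycloaddition in which C3 attacks C4 first and O1 then collapses on C2. The closest known reaction type is the chiral N-triflylphosphoramide-catalysed hetero-Diels–Alder reaction of styrenes with ortho-quinone methides generated from ortho-hydroxybenzyl alcohols; new here are the methide without a substituent at C4 and the β-boryl styrene. Ring C is closed in the intermolecular [4π+2π] mode, which in the stepwise limit is a 6-exo-trig capture of the C2 benzylic cation by O1. The relative configuration comes from suprafacial addition to the E alkene (aryl and boron trans and diequatorial, which is also the outcome of a stepwise closure), and the absolute configuration at C3, and with it C2, comes from the catalyst pocket, which leaves only one enantiotopic alkene face open to the bound methide. Regiochemistry is secured because the para-silyloxy group of ring B and the C–B σ bond both stabilise positive charge at C2, so the boron-bearing carbon is the nucleophilic terminus. Site selectivity on ring A is secured because only the oxygen next to the prenyl group is unprotected, so only the 8-prenyl chroman can form, and the isolated prenyl alkene is less nucleophilic than the donor-substituted styrene used in excess.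

Step 7
Reactants: 12 (2S,3S)-5,7-bis(tert-butyldimethylsilyloxy)-2-[3,4-bis(tert-butyldimethylsilyloxy)phenyl]-8-(3-methylbut-2-en-1-yl)-3-(4,4,5,5-tetramethyl-1,3,2-dioxaborolan-2-yl)chroman
Product: 13 (2R,3S)-5,7-bis(tert-butyldimethylsilyloxy)-2-[3,4-bis(tert-butyldimethylsilyloxy)phenyl]-8-(3-methylbut-2-en-1-yl)chroman-3-ol
Conditions: 30% aq H2O2, pH 7 phosphate buffer, THF, 0 °C to rt
Reagents that add atoms: hydrogen peroxide, OO
Why: Peroxide oxidation of a secondary alkyl boronate proceeds by 1,2-migration of C3 from boron to oxygen with retention, so the (3S) carbinol trans to the aryl group should result, while the buffered medium spares the aryl silyl ethers and neutral H2O2 does not epoxidise the prenyl alkene.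

Step 8
Reactants: 13 (2R,3S)-5,7-bis(tert-butyldimethylsilyloxy)-2-[3,4-bis(tert-butyldimethylsilyloxy)phenyl]-8-(3-methylbut-2-en-1-yl)chroman-3-ol
Product: 14 8-prenylcatechin, (2R,3S)-2-(3,4-dihydroxyphenyl)-8-(3-methylbut-2-en-1-yl)chroman-3,5,7-triol
Conditions: Et3N·3HF (excess), THF/MeCN, rt, argon
Reagents that add atoms: none
Why: Fluoride-mediated cleavage of the four aryl silyl ethers under nearly neutral, non-oxidising conditions, which should leave both stereocentres, the catechol and the acid-sensitive ortho-prenylphenol unit untouched.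

Compound list
1 | 2,4,6-trihydroxybenzaldehyde | O=Cc1c(O)cc(O)cc1O | starting material
2 | prenyl bromide (1-bromo-3-methylbut-2-ene) | CC(C)=CCBr | starting material
3 | 2,4,6-trihydroxy-3-(3-methylbut-2-en-1-yl)benzaldehyde | CC(C)=CCc1c(O)cc(O)c(C=O)c1O | intermediate
4 | 4,6-bis(tert-butyldimethylsilyloxy)-2-hydroxy-3-(3-methylbut-2-en-1-yl)benzaldehyde | CC(C)=CCc1c(O)c(C=O)c(O[Si](C)(C)C(C)(C)C)cc1O[Si](C)(C)C(C)(C)C | intermediate
5 | 3,5-bis(tert-butyldimethylsilyloxy)-2-(hydroxymethyl)-6-(3-methylbut-2-en-1-yl)phenol | CC(C)=CCc1c(O)c(CO)c(O[Si](C)(C)C(C)(C)C)cc1O[Si](C)(C)C(C)(C)C | intermediate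
6 | 3,4-dihydroxybenzaldehyde | O=Cc1ccc(O)c(O)c1 | starting material
7 | 3,4-bis(tert-butyldimethylsilyloxy)benzaldehyde | O=Cc1ccc(O[Si](C)(C)C(C)(C)C)c(O[Si](C)(C)C(C)(C)C)c1 | intermediate
8 | bis(4,4,5,5-tetramethyl-1,3,2-dioxaborolan-2-yl)methane | C(B1OC(C)(C)C(C)(C)O1)B1OC(C)(C)C(C)(C)O1 | starting material
9 | lithiated diborylmethane, lithio-bis(4,4,5,5-tetramethyl-1,3,2-dioxaborolan-2-yl)methane (not isolated) | [Li]C(B1OC(C)(C)C(C)(C)O1)B1OC(C)(C)C(C)(C)O1 | intermediate
10 | (E)-2-[3,4-bis(tert-butyldimethylsilyloxy)styryl]-4,4,5,5-tetramethyl-1,3,2-dioxaborolane | CC(C)(C)[Si](C)(C)Oc1ccc(/C=C/B2OC(C)(C)C(C)(C)O2)cc1O[Si](C)(C)C(C)(C)C | intermediate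
11 | ortho-quinone methide, 3,5-bis(tert-butyldimethylsilyloxy)-6-methylidene-2-(3-methylbut-2-en-1-yl)cyclohexa-2,4-dien-1-one (not isolated) | C=C1C(=O)C(CC=C(C)C)=C(O[Si](C)(C)C(C)(C)C)C=C1O[Si](C)(C)C(C)(C)C | intermediate
12 | (2S,3S)-5,7-bis(tert-butyldimethylsilyloxy)-2-[3,4-bis(tert-butyldimethylsilyloxy)phenyl]-8-(3-methylbut-2-en-1-yl)-3-(4,4,5,5-tetramethyl-1,3,2-dioxaborolan-2-yl)chroman | CC(C)=CCc1c(O[Si](C)(C)C(C)(C)C)cc(O[Si](C)(C)C(C)(C)C)c2c1O[C@H](c1ccc(O[Si](C)(C)C(C)(C)C)c(O[Si](C)(C)C(C)(C)C)c1)[C@@H](B1OC(C)(C)C(C)(C)O1)C2 | intermediate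
13 | (2R,3S)-5,7-bis(tert-butyldimethylsilyloxy)-2-[3,4-bis(tert-butyldimethylsilyloxy)phenyl]-8-(3-methylbut-2-en-1-yl)chroman-3-ol | CC(C)=CCc1c(O[Si](C)(C)C(C)(C)C)cc(O[Si](C)(C)C(C)(C)C)c2c1O[C@H](c1ccc(O[Si](C)(C)C(C)(C)C)c(O[Si](C)(C)C(C)(C)C)c1)[C@@H](O)C2 | intermediate
14 | 8-prenylcatechin, (2R,3S) | CC(C)=CCc1c(O)cc(O)c2c1O[C@H](c1ccc(O)c(O)c1)[C@@H](O)C2 | target

Total step count: 8. Longest linear sequence: 6 steps (1, 2, 3, 6, 7, 8).

Steps most likely to fail

1. Step 6.
- What may go wrong: facial discrimination may be insufficient, because the methide carbon bears no substituent for the catalyst to read. The boryl group may be lost from the cationic intermediate by ipso-substitution instead of ring closure. The methide may self-condense.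
- Fallback: known reaction types only, setting out from 4 and 7 and returning at 12. Wittig olefination of 7 with (triphenylphosphoranylidene)acetaldehyde in toluene gives (E)-3-[3,4-bis(tert-butyldimethylsilyloxy)phenyl]prop-2-enal F1. Iminium/enamine catalysis with (S)-α,α-diphenylprolinol trimethylsilyl ether and 2-nitrobenzoic acid then joins F1 and 4 in a domino oxa-Michael/aldol condensation. This makes the same two bonds of ring C, sets C2 by shielding of one iminium face, and gives (2R)-5,7-bis(tert-butyldimethylsilyloxy)-2-[3,4-bis(tert-butyldimethylsilyloxy)phenyl]-8-(3-methylbut-2-en-1-yl)-2H-chromene-3-carbaldehyde F2. Tsuji–Wilkinson decarbonylation with RhCl(PPh3)3 in warm toluene gives (2S)-5,7-bis(tert-butyldimethylsilyloxy)-2-[3,4-bis(tert-butyldimethylsilyloxy)phenyl]-8-(3-methylbut-2-en-1-yl)-2H-chromene F3, with the same spatial arrangement and a descriptor changed by priorities only. Protoboration with CuCl/Xantphos/NaOt-Bu, B2pin2 and MeOH puts copper on benzylic C4 and boron on C3, anti to the C2 aryl group. It ignores the unactivated prenyl alkene and delivers 12.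

2. Step 2.
- What may go wrong: silylation of the wrong ortho-hydroxyl, or silyl migration between the two ortho oxygens, would redirect the later cycloaddition to the 6-prenyl series.
- Fallback: sets out from 1 and returns at 4, replacing steps 1 and 2, with the position of the prenyl group fixed by a sigmatropic shift instead of by steric bias. Bis-silylation of 1 (TBSCl, imidazole), in which the two ortho-hydroxyls are equivalent, gives 4,6-bis(tert-butyldimethylsilyloxy)-2-hydroxybenzaldehyde F4. Tsuji–Trost O-allylation with tert-butyl 2-methylbut-3-en-2-yl carbonate and Pd(PPh3)4 in THF gives the branched ether 4,6-bis(tert-butyldimethylsilyloxy)-2-(2-methylbut-3-en-2-yloxy)benzaldehyde F5. Aromatic Claisen rearrangement in hot toluene can only reach the one free ortho carbon, so the prenyl group ends up next to the liberated phenol, which is 4.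

3. Step 3.
- What may go wrong: over-reduction through premature methide formation and hydride capture, or oligomerisation of the very electron-rich salicyl alcohol during isolation.
- Fallback: sets out from 4 and returns at 12, with the labile alcohol replaced by a storable methide precursor. Aldehyde 4 is reduced with NaBH4 in EtOH, excess hydride is destroyed with acetone, and the mixture is acidified with AcOH and warmed. The methide formed on purpose is then trapped by the solvent as 3,5-bis(tert-butyldimethylsilyloxy)-2-(ethoxymethyl)-6-(3-methylbut-2-en-1-yl)phenol F6. This ortho-hydroxybenzyl ethyl ether, a known class of methide precursor, is used in place of 5 in step 6. There the chiral acid ionises it to 11 and the cycloaddition gives 12.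

Further compounds
F1 | step 6 | (E)-3-[3,4-bis(tert-butyldimethylsilyloxy)phenyl]prop-2-enal | O=C/C=C/c1ccc(O[Si](C)(C)C(C)(C)C)c(O[Si](C)(C)C(C)(C)C)c1
F2 | step 6 | (2R)-5,7-bis(tert-butyldimethylsilyloxy)-2-[3,4-bis(tert-butyldimethylsilyloxy)phenyl]-8-(3-methylbut-2-en-1-yl)-2H-chromene-3-carbaldehyde | CC(C)=CCc1c(O[Si](C)(C)C(C)(C)C)cc(O[Si](C)(C)C(C)(C)C)c2c1O[C@H](c1ccc(O[Si](C)(C)C(C)(C)C)c(O[Si](C)(C)C(C)(C)C)c1)C(C=O)=C2
F3 | step 6 | (2S)-5,7-bis(tert-butyldimethylsilyloxy)-2-[3,4-bis(tert-butyldimethylsilyloxy)phenyl]-8-(3-methylbut-2-en-1-yl)-2H-chromene | CC(C)=CCc1c(O[Si](C)(C)C(C)(C)C)cc(O[Si](C)(C)C(C)(C)C)c2c1O[C@H](c1ccc(O[Si](C)(C)C(C)(C)C)c(O[Si](C)(C)C(C)(C)C)c1)C=C2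
F4 | step 2 | 4,6-bis(tert-butyldimethylsilyloxy)-2-hydroxybenzaldehyde | O=Cc1c(O)cc(O[Si](C)(C)C(C)(C)C)cc1O[Si](C)(C)C(C)(C)C
F5 | step 2 | 4,6-bis(tert-butyldimethylsilyloxy)-2-(2-methylbut-3-en-2-yloxy)benzaldehyde | C=CC(C)(C)Oc1cc(O[Si](C)(C)C(C)(C)C)cc(O[Si](C)(C)C(C)(C)C)c1C=O
F6 | step 3 | 3,5-bis(tert-butyldimethylsilyloxy)-2-(ethoxymethyl)-6-(3-methylbut-2-en-1-yl)phenol | CCOCc1c(O)c(CC=C(C)C)c(O[Si](C)(C)C(C)(C)C)cc1O[Si](C)(C)C(C)(C)C
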